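The numbers in the tables were computed with constants of no real substance; the scatter is artificial.

In a one-step world a flask that stops has used up a charge, and heat adds nothing. The flask asked about, ochre, and its hotter twin teal show something else.

| setting | ochre | teal | flask |
|---|---|---|---|
| substrate | 0.11 M | 0.11 M | 0.11 M |
| coupling partner | 0.077 M | 0.077 M | 0.0770 M |
| protic impurity | 0.033 M | 0.033 M | 0.0330 M |
| initiator | 1.1 mM | 1.1 mM | 1.1 mM |
| temperature | 100 °C | 106 °C | 100 °C |
| remark | the very flask that is asked about, followed so far | run made earlier |  |
| time |  |  | 80 min |
- ochre (time / min: target / %, substrate / %): 12.0: 36.6, 43.2; 25.0: 36.8, 42.2; 40.0: 35.7, 43.0; 50.0: 35.7, 41.4; 60.0: 36.2, 41.9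
- teal (time / min: target / %, substrate / %): 12.0: 41.2, 41.1; 25.0: 40.4, 41.7; 40.0: 40.3, 41.1; 50.0: 40.8, 41.6; 60.0: 41.0, 42.0

(readings scatter by 0.5 percentage points)
- winter: change nothing and wait 40 min more
- spring: at 80 min raise the temperature by 25 K, then wait 40 min
- summer: at 80 min take out 90% of the released group then present, then wait 40 min
- noon: at 80 min add coupling partner, 50.0% of the amount charged, then wait 40 min
- additions leave the volume as it is
- the analysis behind the earlier runs scatters by 0.5 percentage points, standard deviation
- target, in percent of the substrate first charged, at 80 min
- the remedy with the largest gain of target, or "none" below 2 percentage points (winter / spring / summer / noon / none)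
- target present, in percent of the substrate first charged, after summer
- target present, in percent of the substrate first charged, after noon

Averaged over 5 readings, ochre holds 36.2% target and has used 57.7% of its substrate, so 21.5% is unseen. Teal holds 40.7% and has used 58.5%, so 17.8% is unseen. Heat moved the split and left the used substrate nearly where it was.

We therefore suppose that target and the unseen share interconvert under thermodynamic control. The unseen share over target, the split ratio, is 0.593 in ochre and 0.436 in teal. Integrating van 't Hoff's law between the two temperatures gives a reaction enthalpy of −60.3 kJ mol⁻¹. The same law, 25 K above ochre, gives a ratio of 0.175, so we reckon that spring leaves 49.1% target.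

Used substrate falls short of the partner charge by 0.0136 M. We assign this to the impurity and take partner as the limiting reagent, so we reckon that 0.0194 M of impurity remains. If that remainder first takes its own amount out of noon's 0.0385 M, we reckon that used substrate rises by 17.3% of the charge, and the ratio 0.593 gives 47.1% target, less than we reckon for spring.

The weak link is stretching 6.00 K to 25 K. With half the slope, spring gives 43.6%, less than our noon figure, so the choice of remedy hangs on the slope. But the unseen share fell 3.7 percentage points between the runs, against a scatter of 0.5 points per reading, so we think an error that large unlikely. We commit to 36.2% now, summer unchanged at 36.2%, 47.1% after noon, and spring as best.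

The forecast gives 36.2% now, none as best remedy, 36.2% after summer and 36.2% after noon, reading the runs thus: “A fixed conversion with a temperature-dependent selectivity instead points to a dead initiator or chain”.

The flask gives 36.1% now, best remedy spring with a gain of 12 points, summer 36.1% and noon 41.1%, a gain of 5 points.

The mechanism behind the flask is this:

    initiator → 2 initiating radical (k = 0.00180 s⁻¹, Ea = 122 kJ mol⁻¹)
    coupling partner + first chain carrier → target + second chain carrier (k = 3.30 × 10⁶ L mol⁻¹ s⁻¹, Ea = 19.0 kJ mol⁻¹)
    2 second chain carrier → ended chains (k = 7.90 × 10⁸ L mol⁻¹ s⁻¹, Ea = 10.0 kJ mol⁻¹)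
    substrate + initiating radical → capped initiator + first chain carrier (k = 6.20 × 10⁶ L mol⁻¹ s⁻¹, Ea = 11.0 kJ mol⁻¹)
    coupling partner + protic impurity → quenched reagent (k = 0.270 L mol⁻¹ s⁻¹, Ea = 53.0 kJ mol⁻¹)
    substrate + second chain carrier → released group + first chain carrier (k = 2.30 × 10⁵ L mol⁻¹ s⁻¹, Ea = 10.0 kJ mol⁻¹)
    target ⇌ isomer of the product (K = 0.560, k = 0.0220 s⁻¹, Ea = 115 kJ mol⁻¹, ΔH = −60.0 kJ mol⁻¹)
    (constants at 100 °C)

The neighbouring flask is the same flask with 0.028 M of substrate, and it ends with 0% substrate and 20.8% of its partner left. Applied to its charge, our ratio 0.593 gives that flask 62.8% target. That flask holds 64.1% target and 35.9% isomer of the product, a ratio of 0.560.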